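## Structural features

- The target 27 is a cembranoid: a 14-membered carbocycle (C1–C14) fused across C1–C3 to a δ-lactone. The ring oxygen is on C3, the carbonyl is C16, and C15 carries the methyl C17 and is bonded to C1.
- The macrocycle carries a trans 11,12-epoxide (methyl C20 on C12), a tertiary carbinol at C4 (methyl C18), an exocyclic methylene at C8 (C19) and a secondary allylic hydroperoxide at C7.
- Seven stereocentres are present, (1R,3R,4S,7S,11S,12S,15S). C15 and C1 are neighbours on the lactone, C3 and C4 are contiguous, C11 and C12 are the epoxide carbons, and C7 stands alone next to the alkene.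
- On the lactone chair the C14 arm on C1 and C4 on C3 are cis, and the C15 methyl is trans to the C14 arm. This is the all-equatorial arrangement, so C15 is also the thermodynamically preferred epimer.
- Fragile groups are the hydroperoxide (reductants, bases, metals), which must therefore be made last, the acid-labile trisubstituted epoxide, and the lactone (carbanions, alkoxides, enolisable C15).
- The real difficulty is to close the 14-membered ring on a chain that already carries six stereocentres, two electrophilic oxygen functions and an enolisable lactone, and then to place O2H at C7 with control of position and configuration.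
- The key step exploits the C4–C5–C6 segment: C4 is fully substituted and bears OH, C5 is a methylene, and C6 is allylic to the C7=C8 alkene. C4–OH with C5 is therefore the product of a 2,2-disubstituted 4,5-epoxide opened at its CH2 by a C6 sulfonyl carbanion.

## Logic of the disconnections

**27 to 26.** The C7–O bond is cut and the alkene returned from C8=C19 to C7=C8, which is the retron of a singlet-oxygen ene reaction. The peroxide then enters last and without any reagent that could reduce it, and C7 disappears as a stereocentre. The forward step must take hydrogen from C19 and not from C6, and must attack one face of the alkene in the macrocycle.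

**26 to 25.** A phenylsulfonyl group is placed on C6 (C6–H becomes C6–S). It is the auxiliary that makes C6 a nucleophile. The forward step must remove it reductively without moving the C7=C8 bond and without harming lactone or epoxide; the hydroxyl is γ to sulfur, so no elimination is possible.

**25 to 24.** The C5–C6 bond is cut. The ring opens, the C4 hydroxyl becomes the oxygen of a terminal epoxide with C4 unchanged, and an acyclic seco-sulfone results. The forward step needs α-alkylation of the allyl sulfone anion at C5 in preference to attack on the 11,12-epoxide or on the lactone carbonyl.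

**24 to 23, then to 22 and 6.** The C13–C14 bond is cut by way of a C13=C14 alkene. This is the only unfunctionalised CH2–CH2 link between two halves whose stereocentres come from separate asymmetric reactions, and 6 cannot enolise. The forward olefination must tolerate lactone, two epoxides and the acidic allyl sulfone, and the reduction must spare the trisubstituted alkene.

**6 to 5, 4, 3, then 1 and 2.** The aldehyde goes back to the alcohol, the C11–O and C12–O bonds are cut, the C13 oxygen is removed and the C6–S bond is cut. The C13 hydroxyl serves twice: it directs the epoxidation that sets C11 and C12, and it becomes the union carbonyl. The forward steps need E-selective allylic oxidation at the distal alkene and reagent-controlled epoxidation.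

**22 to 21 to 20.** The sulfone is returned to the sulfide and the C15–C17 bond is cut. The sulfone is made last because its α-protons would interfere with enolate chemistry. The methyl is introduced on the rigid lactone, where the C14 arm on C1 directs it trans.

**20 to 19, 18, 17, 16.** The C5–O epoxide bond is traced to a C5 tosylate displaced by the C4 oxygen. The lactone C3–O bond is traced to a 3,4-epoxide opened at C3 with inversion by the C16 carboxyl group. The 3,4-epoxide is traced to an E-allylic alcohol. One asymmetric epoxidation thus fixes both C3 and C4, and the C4 oxygen is never detached. The forward opening must occur at C3 (six-membered ring) and not at the tertiary C4.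

**16 to 15, then 13 and 14.** The C5 carbonyl is reduced and the C3=C4 bond is cut by cross-metathesis. This gives the E-trisubstituted allylic alcohol in two steps from a terminal alkene.

**13 to 12, 11, then 9 and 10, then 7 and 8.** The C14–S bond, the C1–C15 bond and the N-acyl bond are cut. C1 carries three CH2 arms and is set as the α-carbon of an acyl oxazolidinone whose carbonyl becomes C14. The alkylation must be face-selective, and the reduction must spare the tert-butyl ester.

## Other disconnections considered

**Alternative 1:** The cut is C12–C13 together with the C11–O bond of the epoxide.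
- Forward step: the primary iodide A2 is converted with t-BuLi and CeCl3 into an organocerium reagent that adds to the C12 ketone of the α-chloro ketone A1. The tertiary alkoxide then displaces chloride at C11 with inversion to give the open-chain epoxide A3.
- In favour: the union and the epoxide are made in one flask, with no olefination and reduction. For this region it is more step-economic than steps 16 and 17. No lactone is present during the carbanion step, so on chemoselectivity it is better than the chosen plan.
- Against: the step closes no ring, so a macrocyclisation is still needed. C12 depends on the facial selectivity of addition to an enolisable α-chloro ketone, which is less secure than the reagent-controlled epoxidation of step 3. Three PMB ethers and a silyl ether must later be removed and C16 reoxidised.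
- Comparison: in structure it builds C11/C12 late and the lactone last, whereas the chosen plan carries both finished. In mechanism it uses a hard organometallic on a masked substrate in place of a stabilised carbanion on a functionalised one. In step economy it is shorter at the union and longer in protecting-group traffic.

**Alternative 2:** The cut is C3–C4 together with the lactone C16–O bond.
- Forward step: low-valent titanium from TiCl3 and Zn–Cu couples the C3 aldehyde with the C4 methyl ketone of A4. The C3 alkoxide of the diolate then acylates on the C16 ester to give the macrocyclic lactone A5.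
- In favour: ring and lactone form in one operation, which equals or betters the chosen ring closure in step economy. No carbanion meets a lactone, which is better. The C7 oxygen is in place before cyclisation, which is better for regiochemistry at C7 than the ene reaction of step 20.
- Against: C3 and C4 are both created at the ring closure under substrate control only, where the chosen plan sets them by one reagent-controlled epoxidation. Low-valent titanium deoxygenates epoxides, so the 11,12-epoxide would have to be introduced afterwards on an undirected alkene in the presence of the C8 methylene. The C7 ether must be converted into the hydroperoxide with inversion, and over-reduction to the alkene is possible.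
- Comparison: in structure the stereochemical burden is shifted onto the macrocyclisation. In mechanism it is a reductive carbonyl coupling instead of an SN2 alkylation. In step economy it is equal at the closure and longer afterwards.

**Alternative 3:** The cut is C7–C8.
- Forward step: CrCl2 with catalytic NiCl2 converts the alkenyl iodide of A6 into an alkenylchromium species that adds to the C7 aldehyde, closing the ring as the (7R)-allylic alcohol A7.
- In favour: the organochromium reagent tolerates lactone and epoxide, which is better than a lithiated sulfone. The exocyclic alkene and the C7 oxygen are fixed in position by construction, which is better than steps 19 and 20.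
- Against: the C7 configuration rests on macrocyclic diastereoselection. The alcohol must be turned into the hydroperoxide by displacement with inversion at a secondary allylic carbon, where allylic transposition and ionisation compete. Several equivalents of a divalent chromium salt are needed, and A6 is reached only through the protected sequence of alternative 1.
- Comparison: in structure it is equal (both close the carbocycle next to C7). In mechanism it is a chemoselective carbonyl addition against a carbanion alkylation. In step economy it is poorer, because the peroxide needs extra steps where the chosen plan needs one.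

Key step: step 18

Assumption: C6 in 25 and the geometry of the C13=C14 bond in 23 are left undefined because both are erased (steps 19 and 17); locants are those defined under "Structural features".

Remark: 24 and 25 were checked centre by centre against 27 (C1, C3, C4, C11, C12, C15 and the 7E bond agree) and need no correction. Step 18 does create one stereocentre, C6, which is transient. A butenolide–propionate Michael adduct would carry no absolute configuration, so C1 is set by auxiliary alkylation (step 6) and C15 by lactone methylation (step 14).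

## Steps

Step 1
Reactants: 1 geranyl bromide; 2 sodium benzenesulfinate
Product: 3 geranyl phenyl sulfone, {[(2E)-3,7-dimethylocta-2,6-dien-1-yl]sulfonyl}benzene
Conditions: DMF, rt
Reagents that add atoms: none
Why: SN2 S-alkylation of the sulfinate by the primary allylic bromide in a dipolar aprotic solvent; the E geometry of the alkene is not touched.

Step 2
Reactants: 3 geranyl phenyl sulfone
Product: 4 (2E,6E)-2,6-dimethyl-8-(phenylsulfonyl)octa-2,6-dien-1-ol
Conditions: SeO2 (cat.), t-BuOOH, salicylic acid (cat.), CH2Cl2, rt
Reagents that add atoms: tert-butyl hydroperoxide, CC(C)(C)OO (terminal oxidant; the oxygen is relayed by SeO2)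
Why: Selenium dioxide allylic oxidation (ene reaction, then [2,3]-shift) attacks the electron-richer distal alkene at its E-methyl group and gives the E-allylic alcohol; the alkene next to the sulfonyl group is deactivated.

Step 3
Reactants: 4 (2E,6E)-2,6-dimethyl-8-(phenylsulfonyl)octa-2,6-dien-1-ol
Product: 5 {(2S,3S)-2-methyl-3-[(3E)-3-methyl-5-(phenylsulfonyl)pent-3-en-1-yl]oxiran-2-yl}methanol
Conditions: Ti(OiPr)4 (cat.), L-(+)-diethyl tartrate (cat.), t-BuOOH, 4 Å MS, CH2Cl2, −20 °C
Reagents that add atoms: tert-butyl hydroperoxide, CC(C)(C)OO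
Why: Sharpless asymmetric epoxidation; the L-(+)-tartrate complex delivers oxygen to one face of the E-2-methyl allylic alcohol (reagent control) and sets C11 and C12 as in the target, while the 7,8-alkene has no directing hydroxyl and stays.

Step 4
Reactants: 5 {(2S,3S)-2-methyl-3-[(3E)-3-methyl-5-(phenylsulfonyl)pent-3-en-1-yl]oxiran-2-yl}methanol
Product: 6 (2R,3S)-2-methyl-3-[(3E)-3-methyl-5-(phenylsulfonyl)pent-3-en-1-yl]oxirane-2-carbaldehyde
Conditions: Dess–Martin periodinane, pyridine, CH2Cl2, 0 °C to rt
Reagents that add atoms: none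
Why: Dess–Martin oxidation of the primary alcohol under buffered conditions; the aldehyde has a quaternary α-carbon and can neither enolise nor epimerise (the descriptor at C2 changes by priority only).

Step 5
Reactants: 7 (4S)-4-benzyl-1,3-oxazolidin-2-one; 8 pent-4-enoyl chloride
Product: 9 (4S)-4-benzyl-3-(pent-4-enoyl)-1,3-oxazolidin-2-one
Conditions: n-BuLi, THF, −78 °C to 0 °C
Reagents that add atoms: none
Why: N-acylation of the lithiated oxazolidinone by the acid chloride.

Step 6
Reactants: 9 (4S)-4-benzyl-3-(pent-4-enoyl)-1,3-oxazolidin-2-one; 10 tert-butyl bromoacetate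
Product: 11 tert-butyl (3R)-3-{[(4S)-4-benzyl-2-oxo-1,3-oxazolidin-3-yl]carbonyl}hex-5-enoate
Conditions: NaN(SiMe3)2, THF, −78 °C
Reagents that add atoms: none
Why: Evans alkylation; the chelated Z-sodium enolate is alkylated on the face opposite the benzyl group, which sets C1 under auxiliary control.

Step 7
Reactants: 11 tert-butyl (3R)-3-{[(4S)-4-benzyl-2-oxo-1,3-oxazolidin-3-yl]carbonyl}hex-5-enoate
Product: 12 tert-butyl (3R)-3-(hydroxymethyl)hex-5-enoate
Conditions: LiBH4, H2O (1 equiv), Et2O, 0 °C
Reagents that add atoms: none
Why: Chemoselective borohydride reduction of the activated imide carbonyl frees C14 as the primary alcohol and returns the auxiliary; the tert-butyl ester is too hindered to be reduced or to lactonise.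

Step 8
Reactants: 12 tert-butyl (3R)-3-(hydroxymethyl)hex-5-enoate
Product: 13 tert-butyl (3R)-3-{[(1-phenyl-1H-tetrazol-5-yl)sulfanyl]methyl}hex-5-enoate
Conditions: PPh3, DIAD, THF, 0 °C to rt
Reagents that add atoms: 1-phenyl-1H-tetrazole-5-thiol, Sc1nnnn1-c1ccccc1
Why: Mitsunobu thioetherification of the primary alcohol; the electron-poor heteroaryl sulfide is a weak nucleophile and slow to oxidise, so it is carried as the latent Julia–Kocienski handle.

Step 9
Reactants: 13 tert-butyl (3R)-3-{[(1-phenyl-1H-tetrazol-5-yl)sulfanyl]methyl}hex-5-enoate; 14 methacrolein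
Product: 15 tert-butyl (3R,5E)-6-methyl-7-oxo-3-{[(1-phenyl-1H-tetrazol-5-yl)sulfanyl]methyl}hept-5-enoate
Conditions: second-generation Hoveyda–Grubbs catalyst, RuCl2(H2IMes)(=CH–C6H4-2-OiPr) (5 mol%), CH2Cl2, 40 °C
Reagents that add atoms: none
Why: Olefin cross-metathesis of the terminal alkene with a 1,1-disubstituted enal that does not homodimerise; the trisubstituted enal forms as the E isomer for steric reasons.

Step 10
Reactants: 15 tert-butyl (3R,5E)-6-methyl-7-oxo-3-{[(1-phenyl-1H-tetrazol-5-yl)sulfanyl]methyl}hept-5-enoate
Product: 16 tert-butyl (3R,5E)-7-hydroxy-6-methyl-3-{[(1-phenyl-1H-tetrazol-5-yl)sulfanyl]methyl}hept-5-enoate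
Conditions: NaBH4, CeCl3·7H2O, MeOH, −40 °C
Reagents that add atoms: none
Why: Luche 1,2-reduction of the enal; ester and sulfide are inert.

Step 11
Reactants: 16 tert-butyl (3R,5E)-7-hydroxy-6-methyl-3-{[(1-phenyl-1H-tetrazol-5-yl)sulfanyl]methyl}hept-5-enoate
Product: 17 tert-butyl (3R)-4-[(2S,3S)-3-(hydroxymethyl)-3-methyloxiran-2-yl]-3-{[(1-phenyl-1H-tetrazol-5-yl)sulfanyl]methyl}butanoate
Conditions: Ti(OiPr)4 (cat.), L-(+)-diethyl tartrate (cat.), t-BuOOH, 4 Å MS, CH2Cl2, −20 °C
Reagents that add atoms: tert-butyl hydroperoxide, CC(C)(C)OO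
Why: Sharpless asymmetric epoxidation under reagent control places the C4 oxygen in its final configuration and gives C3 the configuration opposite to the one needed, to be inverted in step 13; the ligand-accelerated epoxidation should be far faster than oxidation of the deactivated sulfide.

Step 12
Reactants: 17 tert-butyl (3R)-4-[(2S,3S)-3-(hydroxymethyl)-3-methyloxiran-2-yl]-3-{[(1-phenyl-1H-tetrazol-5-yl)sulfanyl]methyl}butanoate
Product: 18 tert-butyl (3R)-4-[(2S,3S)-3-methyl-3-({[(4-methylphenyl)sulfonyl]oxy}methyl)oxiran-2-yl]-3-{[(1-phenyl-1H-tetrazol-5-yl)sulfanyl]methyl}butanoate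
Conditions: TsCl, Et3N, DMAP (cat.), CH2Cl2, 0 °C
Reagents that add atoms: 4-methylbenzenesulfonyl chloride, Cc1ccc(cc1)S(Cl)(=O)=O
Why: Sulfonylation of the only hydroxyl turns C5 into a leaving group, and the electron-withdrawing sulfonate disfavours later ionisation at the neighbouring C4.

Step 13
Reactants: 18 tert-butyl (3R)-4-[(2S,3S)-3-methyl-3-({[(4-methylphenyl)sulfonyl]oxy}methyl)oxiran-2-yl]-3-{[(1-phenyl-1H-tetrazol-5-yl)sulfanyl]methyl}butanoate
Product: 20 (4R,6R)-6-[(2S)-2-methyloxiran-2-yl]-4-{[(1-phenyl-1H-tetrazol-5-yl)sulfanyl]methyl}oxan-2-one, via hydroxy tosylate lactone 19 (not isolated)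
Conditions: CF3CO2H, CH2Cl2, 0 °C; evaporate; then DBU, CH2Cl2, rt
Reagents that add atoms: none
Why: Acid-promoted epoxide-opening lactonisation: the tert-butyl ester carbonyl attacks the protonated epoxide at C3 in a 6-exo SN2 opening with inversion (isobutene is lost) and gives the δ-lactone with the correct C3. Base then lets the C4 alkoxide displace the tosylate (Williamson-type epoxide closure) with C4 unchanged.

Step 14
Reactants: 20 (4R,6R)-6-[(2S)-2-methyloxiran-2-yl]-4-{[(1-phenyl-1H-tetrazol-5-yl)sulfanyl]methyl}oxan-2-one
Product: 21 (3S,4R,6R)-3-methyl-6-[(2S)-2-methyloxiran-2-yl]-4-{[(1-phenyl-1H-tetrazol-5-yl)sulfanyl]methyl}oxan-2-one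
Conditions: LiN(iPr)2, THF, −78 °C; then MeI, −78 °C
Reagents that add atoms: iodomethane, CI
Why: Lactone enolate alkylation: iodomethane approaches anti to the side chain on the adjacent carbon and gives the 3,4-trans (all-equatorial) lactone, which sets C15; this is also the more stable epimer, so any cis isomer can be equilibrated with DBU. Lithium ester enolates do not open epoxides at this temperature.

Step 15
Reactants: 21 (3S,4R,6R)-3-methyl-6-[(2S)-2-methyloxiran-2-yl]-4-{[(1-phenyl-1H-tetrazol-5-yl)sulfanyl]methyl}oxan-2-one
Product: 22 (3S,4R,6R)-3-methyl-6-[(2S)-2-methyloxiran-2-yl]-4-{[(1-phenyl-1H-tetrazol-5-yl)sulfonyl]methyl}oxan-2-one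
Conditions: mCPBA (2.5 equiv), CH2Cl2, 0 °C to rt
Reagents that add atoms: 3-chloroperoxybenzoic acid, OOC(=O)c1cccc(Cl)c1
Why: Peracid oxidation of the sulfide to the sulfone; the molecule holds no alkene, and lactone and epoxide are inert to the peracid.

Step 16
Reactants: 22 (3S,4R,6R)-3-methyl-6-[(2S)-2-methyloxiran-2-yl]-4-{[(1-phenyl-1H-tetrazol-5-yl)sulfonyl]methyl}oxan-2-one; 6 (2R,3S)-2-methyl-3-[(3E)-3-methyl-5-(phenylsulfonyl)pent-3-en-1-yl]oxirane-2-carbaldehyde
Product: 23 (3S,4S,6R)-3-methyl-4-{2-[(2S,3S)-2-methyl-3-[(3E)-3-methyl-5-(phenylsulfonyl)pent-3-en-1-yl]oxiran-2-yl]ethenyl}-6-[(2S)-2-methyloxiran-2-yl]oxan-2-one (E/Z mixture at the new C13=C14 bond)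
Conditions: KN(SiMe3)2, DME, −78 °C; then 6, −78 °C to rt
Reagents that add atoms: none
Why: Julia–Kocienski olefination: the metalated tetrazolyl sulfone adds to the non-enolisable aldehyde, and Smiles rearrangement with loss of SO2 and the tetrazolone gives the alkene, whose geometry does not matter. Carbonyl addition at −78 °C should outpace proton transfer from the allylic sulfone and attack on lactone or epoxides.

Step 17
Reactants: 23 (3S,4S,6R)-3-methyl-4-{2-[(2S,3S)-2-methyl-3-[(3E)-3-methyl-5-(phenylsulfonyl)pent-3-en-1-yl]oxiran-2-yl]ethenyl}-6-[(2S)-2-methyloxiran-2-yl]oxan-2-one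
Product: 24 (3S,4R,6R)-3-methyl-4-{2-[(2S,3S)-2-methyl-3-[(3E)-3-methyl-5-(phenylsulfonyl)pent-3-en-1-yl]oxiran-2-yl]ethyl}-6-[(2S)-2-methyloxiran-2-yl]oxan-2-one
Conditions: 2-nitrobenzenesulfonylhydrazide, Et3N, CH2Cl2, rt
Reagents that add atoms: none
Why: Diimide reduction (concerted syn transfer of two hydrogens) is selective for the 1,2-disubstituted alkene over the trisubstituted 7,8-alkene and, unlike catalytic hydrogenation, does not cleave the allylic epoxide.

Step 18
Reactants: 24 (3S,4R,6R)-3-methyl-4-{2-[(2S,3S)-2-methyl-3-[(3E)-3-methyl-5-(phenylsulfonyl)pent-3-en-1-yl]oxiran-2-yl]ethyl}-6-[(2S)-2-methyloxiran-2-yl]oxan-2-one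
Product: 25 (1R,3R,4S,7E,11S,12S,15S)-11,12-epoxy-4-hydroxy-6-(phenylsulfonyl)cembr-7-en-16,3-olide (both C6 epimers)
Conditions: LiN(SiMe3)2 (1.05 equiv), THF (2 mM), −78 °C to rt; then H2O
Reagents that add atoms: none
Why: Intramolecular alkylation of a sulfone-stabilised allylic carbanion by an epoxide, the classical carbanion macrocyclisation of terpenoid synthesis: the base removes a C6 proton (about three pKa units more acidic than the lactone C15–H, so one equivalent leaves C15 alone) and the lithiated carbon attacks the unsubstituted epoxide carbon C5 from the side opposite the C5–O bond (SN2). The 14-membered ring closes in the endo mode of an epoxide opening: C4 and C5 both become ring atoms and the oxygen stays on C4 as the alkoxide, so C4 keeps the configuration set in step 11 and no existing stereocentre is touched. The only new stereocentre is C6, formed without control, which does not matter because step 19 removes the sulfonyl group. The step needs α-attack of the allyl sulfone anion (normal for alkylation of lithiated allyl sulfones), attack on the 4,5- and not the 11,12-epoxide (the terminal CH2 is far more accessible, and the E-alkene between C6 and C11/C12 would have to sit in a six- or seven-membered ring), and alkylation in preference to acylation by the lactone. The last point is the weak one: it is helped by the C15 methyl, which makes C16 an α-branched, hindered carbonyl, by the bulk and delocalisation of the carbanion, by lithium coordination to the epoxide oxygen and by the irreversibility of the C–C bond formation, while high dilution suppresses intermolecular reaction. The product is a γ-hydroxy sulfone and cannot undergo Julia-type elimination.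

Step 19
Reactants: 25 (1R,3R,4S,7E,11S,12S,15S)-11,12-epoxy-4-hydroxy-6-(phenylsulfonyl)cembr-7-en-16,3-olide
Product: 26 (1R,3R,4S,7E,11S,12S,15S)-11,12-epoxy-4-hydroxycembr-7-en-16,3-olide
Conditions: Na(Hg) (6% Na), Na2HPO4, MeOH–THF, −20 °C
Reagents that add atoms: none
Why: Reductive desulfonylation by electron transfer; the buffer keeps methoxide from opening the lactone, and at low temperature the allyl anion should be protonated at C6, which keeps the trisubstituted E-alkene at C7–C8.

Step 20
Reactants: 26 (1R,3R,4S,7E,11S,12S,15S)-11,12-epoxy-4-hydroxycembr-7-en-16,3-olide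
Product: 27 (1R,3R,4S,7S,11S,12S,15S)-11,12-epoxy-7-hydroperoxy-4-hydroxycembr-8(19)-en-16,3-olide (CNP0319766.2)
Conditions: O2, visible light, tetraphenylporphyrin (cat.), CH2Cl2, −20 °C
Reagents that add atoms: dioxygen, O=O
Why: Schenck ene reaction of singlet oxygen: oxygen bonds to C7 while a hydrogen of the C19 methyl on the more crowded side of the alkene is transferred (cis effect), which moves the alkene to C8=C19. C7 is set by attack on the exposed face of the alkene in the macrocycle; the 8-hydroperoxy-6-ene regioisomer and the C7 epimer are the expected by-products, to be removed by chromatography.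

## Compound list

1 | geranyl bromide | CC(C)=CCC/C(C)=C/CBr | starting material
2 | sodium benzenesulfinate | [Na+].[O-]S(=O)c1ccccc1 | starting material
3 | geranyl phenyl sulfone | CC(C)=CCC/C(C)=C/CS(=O)(=O)c1ccccc1 | intermediate
4 | (2E,6E)-2,6-dimethyl-8-(phenylsulfonyl)octa-2,6-dien-1-ol | OC/C(C)=C/CC/C(C)=C/CS(=O)(=O)c1ccccc1 | intermediate
5 | {(2S,3S)-2-methyl-3-[(3E)-3-methyl-5-(phenylsulfonyl)pent-3-en-1-yl]oxiran-2-yl}methanol | OC[C@]1(C)O[C@H]1CC/C(C)=C/CS(=O)(=O)c1ccccc1 | intermediate
6 | (2R,3S)-2-methyl-3-[(3E)-3-methyl-5-(phenylsulfonyl)pent-3-en-1-yl]oxirane-2-carbaldehyde | O=C[C@]1(C)O[C@H]1CC/C(C)=C/CS(=O)(=O)c1ccccc1 | intermediate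
7 | (4S)-4-benzyl-1,3-oxazolidin-2-one | O=C1N[C@@H](Cc2ccccc2)CO1 | starting material
8 | pent-4-enoyl chloride | C=CCCC(=O)Cl | starting material
9 | (4S)-4-benzyl-3-(pent-4-enoyl)-1,3-oxazolidin-2-one | C=CCCC(=O)N1[C@@H](Cc2ccccc2)COC1=O | intermediate
10 | tert-butyl bromoacetate | CC(C)(C)OC(=O)CBr | starting material
11 | tert-butyl (3R)-3-{[(4S)-4-benzyl-2-oxo-1,3-oxazolidin-3-yl]carbonyl}hex-5-enoate | C=CC[C@H](CC(=O)OC(C)(C)C)C(=O)N1[C@@H](Cc2ccccc2)COC1=O | intermediate
12 | tert-butyl (3R)-3-(hydroxymethyl)hex-5-enoate | C=CC[C@H](CC(=O)OC(C)(C)C)CO | intermediate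
13 | tert-butyl (3R)-3-{[(1-phenyl-1H-tetrazol-5-yl)sulfanyl]methyl}hex-5-enoate | C=CC[C@H](CC(=O)OC(C)(C)C)CSc1nnnn1-c1ccccc1 | intermediate
14 | methacrolein (2-methylprop-2-enal) | CC(=C)C=O | starting material
15 | tert-butyl (3R,5E)-6-methyl-7-oxo-3-{[(1-phenyl-1H-tetrazol-5-yl)sulfanyl]methyl}hept-5-enoate | O=C/C(C)=C/C[C@H](CC(=O)OC(C)(C)C)CSc1nnnn1-c1ccccc1 | intermediate
16 | tert-butyl (3R,5E)-7-hydroxy-6-methyl-3-{[(1-phenyl-1H-tetrazol-5-yl)sulfanyl]methyl}hept-5-enoate | OC/C(C)=C/C[C@H](CC(=O)OC(C)(C)C)CSc1nnnn1-c1ccccc1 | intermediate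
17 | tert-butyl (3R)-4-[(2S,3S)-3-(hydroxymethyl)-3-methyloxiran-2-yl]-3-{[(1-phenyl-1H-tetrazol-5-yl)sulfanyl]methyl}butanoate | OC[C@]1(C)O[C@H]1C[C@H](CC(=O)OC(C)(C)C)CSc1nnnn1-c1ccccc1 | intermediate
18 | tert-butyl (3R)-4-[(2S,3S)-3-methyl-3-({[(4-methylphenyl)sulfonyl]oxy}methyl)oxiran-2-yl]-3-{[(1-phenyl-1H-tetrazol-5-yl)sulfanyl]methyl}butanoate | Cc1ccc(cc1)S(=O)(=O)OC[C@]1(C)O[C@H]1C[C@H](CC(=O)OC(C)(C)C)CSc1nnnn1-c1ccccc1 | intermediate
19 | hydroxy tosylate lactone, (4R,6R)-6-[(2S)-2-hydroxy-1-{[(4-methylphenyl)sulfonyl]oxy}propan-2-yl]-4-{[(1-phenyl-1H-tetrazol-5-yl)sulfanyl]methyl}oxan-2-one | c1ccccc1-n1nnnc1SC[C@@H]1C[C@@H](OC(=O)C1)[C@@](C)(O)COS(=O)(=O)c1ccc(C)cc1 | intermediate (not isolated)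
20 | (4R,6R)-6-[(2S)-2-methyloxiran-2-yl]-4-{[(1-phenyl-1H-tetrazol-5-yl)sulfanyl]methyl}oxan-2-one | c1ccccc1-n1nnnc1SC[C@@H]1C[C@@H](OC(=O)C1)[C@]1(C)CO1 | intermediate
21 | (3S,4R,6R)-3-methyl-6-[(2S)-2-methyloxiran-2-yl]-4-{[(1-phenyl-1H-tetrazol-5-yl)sulfanyl]methyl}oxan-2-one | c1ccccc1-n1nnnc1SC[C@@H]1C[C@@H](OC(=O)[C@H]1C)[C@]1(C)CO1 | intermediate
22 | (3S,4R,6R)-3-methyl-6-[(2S)-2-methyloxiran-2-yl]-4-{[(1-phenyl-1H-tetrazol-5-yl)sulfonyl]methyl}oxan-2-one | O=S(=O)(c1nnnn1-c1ccccc1)C[C@@H]1C[C@@H](OC(=O)[C@H]1C)[C@]1(C)CO1 | intermediate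
23 | (3S,4S,6R)-3-methyl-4-{2-[(2S,3S)-2-methyl-3-[(3E)-3-methyl-5-(phenylsulfonyl)pent-3-en-1-yl]oxiran-2-yl]ethenyl}-6-[(2S)-2-methyloxiran-2-yl]oxan-2-one (E/Z mixture) | O=S(=O)(c1ccccc1)C/C=C(\C)CC[C@@H]1O[C@@]1(C)C=C[C@@H]1C[C@@H](OC(=O)[C@H]1C)[C@]1(C)CO1 | intermediate
24 | (3S,4R,6R)-3-methyl-4-{2-[(2S,3S)-2-methyl-3-[(3E)-3-methyl-5-(phenylsulfonyl)pent-3-en-1-yl]oxiran-2-yl]ethyl}-6-[(2S)-2-methyloxiran-2-yl]oxan-2-one | O=S(=O)(c1ccccc1)C/C=C(\C)CC[C@@H]1O[C@@]1(C)CC[C@@H]1C[C@@H](OC(=O)[C@H]1C)[C@]1(C)CO1 | intermediate
25 | (1R,3R,4S,7E,11S,12S,15S)-11,12-epoxy-4-hydroxy-6-(phenylsulfonyl)cembr-7-en-16,3-olide (both C6 epimers) | C1(S(=O)(=O)c2ccccc2)/C=C(\C)CC[C@@H]2O[C@@]2(C)CC[C@@H]2C[C@@H](OC(=O)[C@H]2C)[C@@](C)(O)C1 | intermediate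
26 | (1R,3R,4S,7E,11S,12S,15S)-11,12-epoxy-4-hydroxycembr-7-en-16,3-olide | C1/C=C(\C)CC[C@@H]2O[C@@]2(C)CC[C@@H]2C[C@@H](OC(=O)[C@H]2C)[C@@](C)(O)C1 | intermediate
27 | (1R,3R,4S,7S,11S,12S,15S)-11,12-epoxy-7-hydroperoxy-4-hydroxycembr-8(19)-en-16,3-olide | C=C1CC[C@@H]2O[C@@]2(C)CC[C@@H]2C[C@@H](OC(=O)[C@H]2C)[C@@](C)(O)CC[C@@H]1OO | target

## Step count and least certain steps

Total step count: 20. Longest linear sequence: 16 steps (steps 5 to 20).

**Step 18 (key step).** The most likely failure is acylation: the carbanion adds to the lactone carbonyl to give a 12-membered β-keto sulfone. Lactones are intrinsically more electrophilic towards lithiated sulfones than epoxides are. Proton transfer from C15 and oligomerisation are lesser risks. The fallback removes the competing electrophile and keeps the same bond formation; it sets out from 24 and comes back at 25. The lactone of 24 is reduced with iBu2AlH at −78 °C to the lactol F1. This is silylated with t-BuMe2SiCl and imidazole to the silyl acetal F2, which has neither an electrophilic carbonyl nor an acidic C15–H. F2 is cyclised with LiN(SiMe3)2 as in step 18 to the macrocyclic silyl acetal F3. Bu4NF frees the macrocyclic lactol F4, and oxidation with PhI(OAc)2 and catalytic TEMPO returns the lactone 25.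

**Step 20.** The most likely failure is poor facial selectivity of the attack of singlet oxygen on the macrocyclic alkene, or hydrogen abstraction from C6 instead of C19; the ring conformation is the only control element. The fallback makes the wrong epimer productive by a substitution with inversion; it sets out from 26 and comes back at 27. The C7-epimeric hydroperoxide F5 that accompanies 27 is separated and reduced with PPh3 to the (7R)-allylic alcohol F6. The secondary hydroxyl is mesylated (MsCl, Et3N; the tertiary C4 hydroxyl does not react) to the mesylate F7. Displacement with H2O2 and KOH in an SN2 reaction inverts C7 and gives 27. The regioisomeric 8-hydroperoxide cannot be recovered in this way.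

**Step 16.** The most likely failure is proton transfer from the acidic allylic sulfone CH2 of 6 to the metalated tetrazolyl sulfone, or self-condensation of that sulfone, in place of carbonyl addition. The fallback performs the union before the phenyl sulfone is present; it sets out from 22 and comes back at 24.
- Geranyl acetate F8 is oxidised (SeO2, t-BuOOH) to the hydroxy acetate F9.
- F9 is epoxidised as in step 3 to the epoxy alcohol F10 and oxidised as in step 4 to the epoxy aldehyde F11.
- Julia–Kocienski reaction of F11 with 22 gives the alkene F12, and diimide reduction gives the saturated allylic acetate F13.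
- Substitution of the acetate by 2 under catalysis by the zerovalent palladium complex Pd(PPh3)4 gives 24.
The risk of this fallback is partial loss of the 7E geometry in the allyl–palladium intermediate.

**Step 13.** The most likely failure is opening of the protonated epoxide at the tertiary C4 (a seven-membered lactone or solvolysis), or participation of the sulfide sulfur, in place of the 6-exo attack at C3. The fallback separates the opening from the acid step; it sets out from 17 and comes back at 20.
- 17 is opened with benzoic acid and Ti(OiPr)4, which directs the carboxylate to C3 with inversion, to give the benzoate diol F14.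
- K2CO3 in MeOH removes the benzoate to give the triol ester F15.
- CF3CO2H then cleaves the tert-butyl ester with no epoxide present, and the C3 hydroxyl lactonises to the lactone diol F16.
- Selective tosylation of the primary hydroxyl gives 19, and DBU closes the epoxide to 20.

## Further compounds

F1 | step 18 | lactol of 24 (C16 hemiacetal, both anomers) | O=S(=O)(c1ccccc1)C/C=C(\C)CC[C@@H]1O[C@@]1(C)CC[C@@H]1C[C@@H](OC(O)[C@H]1C)[C@]1(C)CO1
F2 | step 18 | tert-butyldimethylsilyl acetal of F1 | O=S(=O)(c1ccccc1)C/C=C(\C)CC[C@@H]1O[C@@]1(C)CC[C@@H]1C[C@@H](OC(O[Si](C)(C)C(C)(C)C)[C@H]1C)[C@]1(C)CO1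
F3 | step 18 | macrocyclic C6 sulfone with C4 hydroxyl and C16 silyl acetal | C1(S(=O)(=O)c2ccccc2)/C=C(\C)CC[C@@H]2O[C@@]2(C)CC[C@@H]2C[C@@H](OC(O[Si](C)(C)C(C)(C)C)[C@H]2C)[C@@](C)(O)C1
F4 | step 18 | macrocyclic lactol of 25 | C1(S(=O)(=O)c2ccccc2)/C=C(\C)CC[C@@H]2O[C@@]2(C)CC[C@@H]2C[C@@H](OC(O)[C@H]2C)[C@@](C)(O)C1
F5 | step 20 | (7R)-hydroperoxide, C7 epimer of 27 | C=C1CC[C@@H]2O[C@@]2(C)CC[C@@H]2C[C@@H](OC(=O)[C@H]2C)[C@@](C)(O)CC[C@H]1OO
F6 | step 20 | (7R)-allylic alcohol | C=C1CC[C@@H]2O[C@@]2(C)CC[C@@H]2C[C@@H](OC(=O)[C@H]2C)[C@@](C)(O)CC[C@H]1O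
F7 | step 20 | (7R)-methanesulfonate | C=C1CC[C@@H]2O[C@@]2(C)CC[C@@H]2C[C@@H](OC(=O)[C@H]2C)[C@@](C)(O)CC[C@H]1OS(C)(=O)=O
F8 | step 16 | geranyl acetate | CC(C)=CCC/C(C)=C/COC(C)=O
F9 | step 16 | (2E,6E)-8-hydroxy-3,7-dimethylocta-2,6-dien-1-yl acetate | OC/C(C)=C/CC/C(C)=C/COC(C)=O
F10 | step 16 | (2E)-5-[(2S,3S)-3-(hydroxymethyl)-3-methyloxiran-2-yl]-3-methylpent-2-en-1-yl acetate | OC[C@]1(C)O[C@H]1CC/C(C)=C/COC(C)=O
F11 | step 16 | (2E)-5-[(2S,3R)-3-formyl-3-methyloxiran-2-yl]-3-methylpent-2-en-1-yl acetate | O=C[C@]1(C)O[C@H]1CC/C(C)=C/COC(C)=O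
F12 | step 16 | C6 acetate analogue of 23 (C13=C14 alkene, E/Z mixture) | CC(=O)OC/C=C(\C)CC[C@@H]1O[C@@]1(C)C=C[C@@H]1C[C@@H](OC(=O)[C@H]1C)[C@]1(C)CO1
F13 | step 16 | C6 acetate analogue of 24 | CC(=O)OC/C=C(\C)CC[C@@H]1O[C@@]1(C)CC[C@@H]1C[C@@H](OC(=O)[C@H]1C)[C@]1(C)CO1
F14 | step 13 | C3 benzoate, C4/C5 diol tert-butyl ester | OC[C@](C)(O)[C@H](OC(=O)c1ccccc1)C[C@H](CC(=O)OC(C)(C)C)CSc1nnnn1-c1ccccc1
F15 | step 13 | C3/C4/C5 triol tert-butyl ester | OC[C@](C)(O)[C@H](O)C[C@H](CC(=O)OC(C)(C)C)CSc1nnnn1-c1ccccc1
F16 | step 13 | lactone diol, (4R,6R)-6-[(2S)-1,2-dihydroxypropan-2-yl]-4-{[(1-phenyl-1H-tetrazol-5-yl)sulfanyl]methyl}oxan-2-one | c1ccccc1-n1nnnc1SC[C@@H]1C[C@@H](OC(=O)C1)[C@@](C)(O)CO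
A1 | alternative 1 | (3R)-3-chloro-6-iodohept-6-en-2-one | C=C(I)CC[C@@H](Cl)C(C)=O
A2 | alternative 1 | C13 primary iodide with PMB ethers at O3, O7 and O16 and a triethylsilyl ether at O4 | ICC[C@H](C[C@@H](OCc1ccc(OC)cc1)[C@@](C)(O[Si](CC)(CC)CC)CCCOCc1ccc(OC)cc1)[C@H](C)COCc1ccc(OC)cc1
A3 | alternative 1 | open-chain 11,12-epoxide with C8 alkenyl iodide | C=C(I)CC[C@@H]1O[C@@]1(C)CC[C@H](C[C@@H](OCc1ccc(OC)cc1)[C@@](C)(O[Si](CC)(CC)CC)CCCOCc1ccc(OC)cc1)[C@H](C)COCc1ccc(OC)cc1
A4 | alternative 2 | seco C3 aldehyde / C4 methyl ketone / C16 methyl ester | CC(=O)CC[C@@H](OCc1ccc(OC)cc1)C(=C)CC/C=C(\C)CC[C@H](CC=O)[C@H](C)C(=O)OC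
A5 | alternative 2 | macrocyclic lactone with C4 hydroxyl, C11=C12 alkene and C7 PMB ether | C=C1CC/C=C(\C)CC[C@@H]2C[C@@H](OC(=O)[C@H]2C)[C@@](C)(O)CC[C@H]1OCc1ccc(OC)cc1
A6 | alternative 3 | seco C8 alkenyl iodide / C7 aldehyde with lactone, epoxide and C4 triethylsilyl ether | C=C(I)CC[C@@H]1O[C@@]1(C)CC[C@@H]1C[C@@H](OC(=O)[C@H]1C)[C@@](C)(O[Si](CC)(CC)CC)CCC=O
A7 | alternative 3 | macrocyclic (7R)-allylic alcohol with C4 triethylsilyl ether | C=C1CC[C@@H]2O[C@@]2(C)CC[C@@H]2C[C@@H](OC(=O)[C@H]2C)[C@@](C)(O[Si](CC)(CC)CC)CC[C@H]1O
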